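## Analysis of the target

Numbering used throughout: C1–C15 along the chain; C16 and C17 are the methyls on C15, C18 the methyl on C11, C19 the methyl on C7, C20 the methylene on C3.

1. The target is a C20 isoprenoid chain. It ends on one side in a 2,2,6,6-tetrasubstituted oxane (O–C11–C12–C13–C14–C15) and on the other in a 3-methylidene-1,2-diol diacetate (C1, C2, C3=C20).
2. There are three stereocentres: C2 (R, secondary allylic acetate), C7 (R, methyl-bearing methine) and C11 (S, fully substituted ether carbon). Neighbouring centres are insulated by three methylenes (C4–C6 and C8–C10), so none can steer another and each must arrive with its own absolute configuration.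
3. For the same reason, any stereochemical leak gives diastereomers that differ only at remote centres and cannot be expected to separate. This argues against late catalyst-controlled steps of imperfect selectivity.
4. C11 is the hardest centre in principle (methyl against two methylene chains on a tertiary ether carbon). However, C9–C18 are the skeleton of linalool 1, and closing O–C15 creates no stereocentre, so this part can be bought.
5. Sensitive groups are the allylic C2–O bond (ionisation, π-allyl formation), the 1,1-disubstituted C3=C20 alkene (migration to the trisubstituted position), the di-tertiary ether (strong acid) and the acetates (bases, organometallics). The acetates therefore come last and C2 is carried as an acetal.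
6. The feature on which the strategy turns is C3, the only branching sp2 carbon, bonded to methylene C20, to C4 and to stereocentre C2. C1–C2–C3 is a glyceric acid backbone with C3 at the ester oxidation level, and C4 and C20 are the two carbons of a terminal alkene added across it. C3–C4–C20 is thus a ring-opened cyclopropanol.
7. The difficulty is economy rather than any ring: twenty carbons and three independent stereocentres must be joined in few steps, and C3 must be built next to C2 without making C2 enolisable.

## Retrosynthetic reasoning

**C1–O and C2–O acyl bonds.** Target 16 is cut back to diol 15 and then to acetonide 14. The acetates would not survive the organometallic steps, and the acetonide is the form in which C1 and C2 are bought in ester 9. The forward reactions are a mild acetal hydrolysis and an acetylation.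

**C3=C20 π bond and C4–H bond.** These are not made by carbonyl olefination. Acetonide 14 is traced to allylic bromide 13 and further, through mesylate 12, to cyclopropanol 11, in which C4 and C20 are still bonded to each other. The forward direction opens the strained C4–C20 bond on ionisation at C3 (cyclopropyl-to-allyl cation rearrangement) and then delivers hydride to C4, which leaves the alkene at C3=C20. The three carbons are cut here because the strain of 11 pays for the least stable alkene isomer, and C2 is never α to a carbonyl.

**C3–C4 and C3–C20 (key disconnection).** Cyclopropanol 11 is cut into terminal alkene 8 and ester 9. Both carbon–carbon bonds to C3 are formed in one titanium-mediated step from two unactivated groups. The gain is that the head fragment needs no preparation: 9 is commercial, and alkene 8 carries no functional group that the step could confuse. The forward reaction must exchange the alkene onto titanium and must not enolise C2.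

**C5–C6.** Alkene 8 is cut between C5 and C6 into tosylate 7, which comes from alcohol 6, and a three-carbon allyl nucleophile. This places the terminal alkene (C4=C20) exactly where the key step needs it, and uses a primary sulfonate displacement that does not touch C7.

**C8–C9.** Alcohol 6 is cut into alkylborane 5, from vinyl oxane 3, and bromo alcohol 4. The cut lies next to the bought stereocentre C7 but not at it, and it uses the vinyl group of 3 as a latent C9 nucleophile. The forward reaction is an alkyl–alkyl cross-coupling at a β-branched primary bromide.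

**O–C15.** Vinyl oxane 3 is opened to linalool 1. The forward ring closure adds the tertiary hydroxyl across the trisubstituted alkene and leaves the configuration at C11 untouched.

## Alternatives that were turned down

**Alternative 1: (textbook) C3=C20 by carbonyl methylenation, C3–C4 by acylation.**
- Forward key step: Wittig methylenation of ketone A1. A1 would come from acylating the chain Grignard reagent A2 with an activated derivative of 9.
- Structure: in A1 the stereocentre C2 is α to a ketone and carries a β-oxygen (the C1–O of the dioxolane).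
- Mechanism: a basic ylide can enolise towards C2, which epimerises it or expels the C1 oxygen. A C2 epimer is a remote diastereomer that would travel to the end.
- Step economy: A2 needs hydroboration/bromination and magnesium insertion on a chain alkene, 9 needs activation, and C20 comes from a separate reagent. That is five operations for what steps 5–7 do in three.

**Alternative 2: C9=C10 by olefination of the two terpene halves.**
- Forward key step: Wittig reaction of aldehyde A3 (ozonolysis of 3) with the ylide of phosphonium salt A4, giving diene A5, followed by saturation of C9=C10.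
- Structure: A3 is a neopentyl-type aldehyde on a quaternary carbon and should react sluggishly with a non-stabilised ylide.
- Mechanism: the hindered C9=C10 alkene must then be reduced beside the trisubstituted tail alkene.
- Step economy (decisive): the tail of A5 delivers C3 with C2 and C20 as two methyl groups. C1 is missing, and no single reaction adds it to one methyl while moving the alkene to the other. Three carbons must be cut off by ozonolysis and the head built anyway, at least four operations more than the chosen route.

**Alternative 3: C2–O by catalytic asymmetric epoxidation, C3=C20 by epoxide-to-allylic-alcohol isomerisation.**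
- Forward key step: Sharpless epoxidation of the E-allylic alcohol A6 to epoxy alcohol A7, then titanium-mediated isomerisation of A7 to diol 15.
- Structure: C2 would be set by catalyst control, which is never absolute. The minor epoxide ends as the C2 epimer of 15, a diastereomer differing only at a centre five atoms from C7.
- Mechanism: the isomerisation must remove a proton from C20 and not from C4. Only delivery by the C1 alkoxide favours this, and the C3=C4 isomer is the thermodynamic alternative.
- Step economy: A6 needs a stereodefined E-trisubstituted alkene built onto the chain (alkyne, carbometallation, hydroxymethylation), so nothing is saved.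

Key step: step 5

Assumption: (R)-linalool 1, (R)-3-bromo-2-methylpropan-1-ol 4 and methyl (S)-2,2-dimethyl-1,3-dioxolane-4-carboxylate 9 are bought in high enantiomeric purity; C11, C7 and C2 of the target rest on these three materials alone.

## Route

Step 1
Reactants: 1 (R)-linalool [(3R)-3,7-dimethylocta-1,6-dien-3-ol]
Product: 3 (2R)-2-ethenyl-2,6,6-trimethyloxane, via alkylmercury acetate 2 (not isolated)
Conditions: Hg(OAc)2 (1.05 equiv), dry THF, 0 °C to rt; then NaBH4, aq. NaOH, 0 °C
Reagents that add atoms: none
Why: Intramolecular alkoxymercuration–demercuration: the tertiary hydroxyl opens the mercurinium ion of the trisubstituted C14=C15 alkene at the tertiary carbon C15 (Markovnikov, six-membered ring), while the vinyl group has no internal nucleophile within reach; NaBH4 then replaces mercury at C14 by hydrogen. The C11–O bond is never broken, so the configuration of 1 becomes C11 of the target (the descriptor is R only because the vinyl group outranks the ring methylene).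

Step 2
Reactants: 3 (2R)-2-ethenyl-2,6,6-trimethyloxane; 4 (2R)-3-bromo-2-methylpropan-1-ol
Product: 6 (2S)-2-methyl-5-[(2S)-2,6,6-trimethyloxan-2-yl]pentan-1-ol, via alkylborane 5 (not isolated)
Conditions: 9-BBN, THF, rt to 60 °C; then 4 (limiting), NiCl2·glyme (6 mol%), trans-N,N′-dimethylcyclohexane-1,2-diamine (8 mol%), KOt-Bu (2.2 equiv), i-BuOH, dioxane, rt; aqueous work-up
Reagents that add atoms: none
Why: 9-BBN places boron on the terminal carbon C9 of the vinyl group, and a nickel/diamine-catalysed alkyl–alkyl Suzuki–Miyaura coupling joins C9 to the bromide carbon C8; this catalyst class activates primary bromides by halogen abstraction and is therefore indifferent to the β-branch at C7. C7 is not a reacting centre and keeps its configuration (the descriptor becomes S by priority change only); the hydroxyl is carried as its alkoxide.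

Step 3
Reactants: 6 (2S)-2-methyl-5-[(2S)-2,6,6-trimethyloxan-2-yl]pentan-1-ol
Product: 7 (2S)-2-methyl-5-[(2S)-2,6,6-trimethyloxan-2-yl]pentyl 4-methylbenzenesulfonate
Conditions: TsCl, Et3N, DMAP (cat.), CH2Cl2, 0 °C to rt
Reagents that add atoms: 4-methylbenzenesulfonyl chloride, Cc1ccc(cc1)S(=O)(=O)Cl
Why: Standard sulfonylation of a primary alcohol, which activates C6 for displacement; no stereocentre takes part.

Step 4
Reactants: 7 (2S)-2-methyl-5-[(2S)-2,6,6-trimethyloxan-2-yl]pentyl 4-methylbenzenesulfonate
Product: 8 (2S)-2,6,6-trimethyl-2-[(4S)-4-methyloct-7-en-1-yl]oxane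
Conditions: CH2=CHCH2MgCl (2 equiv), Li2CuCl4 (5 mol%), THF, −20 °C to rt
Reagents that add atoms: allylmagnesium chloride, C=CC[Mg]Cl
Why: Copper-catalysed Grignard cross-coupling displaces the primary tosylate at C6 in SN2 fashion and adds C5, C4 and C20 as the terminal alkene the key step needs; β-branched primary sulfonates are classical partners in this kind of isoprenoid chain extension.

Step 5
Reactants: 8 (2S)-2,6,6-trimethyl-2-[(4S)-4-methyloct-7-en-1-yl]oxane; 9 methyl (4S)-2,2-dimethyl-1,3-dioxolane-4-carboxylate
Product: 11 1-[(4S)-2,2-dimethyl-1,3-dioxolan-4-yl]-2-{(3S)-3-methyl-6-[(2S)-2,6,6-trimethyloxan-2-yl]hexyl}cyclopropan-1-ol (hydroxyl trans to the hexyl chain; both ring diastereomers of this kind), via titanacyclopropane 10 (not isolated)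
Conditions: 8 (1 equiv), 9 (2 equiv), ClTi(OiPr)3 (2 equiv), c-C5H9MgCl (4.5 equiv, slow addition), THF, rt; aq. NH4Cl
Reagents that add atoms: none
Why: This is the Kulinkovich hydroxycyclopropanation of an ester in its alkene ligand-exchange variant, a known titanium-mediated reaction of esters with terminal alkenes. ClTi(OiPr)3 and two equivalents of c-C5H9MgCl give a dicyclopentyltitanium species that loses cyclopentane to form the titanacyclopropane of cyclopentene, which exchanges its disubstituted alkene for the monosubstituted alkene of 8 to give 10. The ester carbonyl of 9 inserts into the less hindered Ti–C20 bond (first bond, C3–C20), methoxide is expelled to leave a β-titanio ketone, and the remaining Ti–C4 bond adds to that ketone in a 3-exo-trig closure (second bond, C3–C4), so the ring C3–C4–C20 arises by a formal [2+1] union of the ester carbon with the alkene. Two stereocentres arise, C3 and C4: their relative configuration (hydroxyl trans to the chain) is fixed in the ring-closing step by the titanium-bridged transition state, as is usual for substituted titanacyclopropanes, and their absolute sense relative to C2 is deliberately left open because both centres are erased in steps 6 and 7. C2, α to the ester, should not be enolised, since the Grignard reagent is consumed by titanium as it is added and the titanium intermediates are not basic, so the configuration bought with 9 is kept. The step needs ligand exchange to win over direct Grignard addition to 9, which slow addition of the secondary Grignard reagent and the excess of the inexpensive ester secure; 8 offers only one alkene and its oxane ether is inert. The gain is that C3 receives both of its carbon–carbon bonds from an ester and a terminal alkene, without a preformed organometallic or halide of either fragment.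

Step 6
Reactants: 11 1-[(4S)-2,2-dimethyl-1,3-dioxolan-4-yl]-2-{(3S)-3-methyl-6-[(2S)-2,6,6-trimethyloxan-2-yl]hexyl}cyclopropan-1-ol
Product: 13 (4R)-4-{(2E,6S)-1-bromo-6-methyl-9-[(2S)-2,6,6-trimethyloxan-2-yl]non-2-en-2-yl}-2,2-dimethyl-1,3-dioxolane, via cyclopropyl mesylate 12 (not isolated)
Conditions: MsCl, Et3N, Et2O, 0 °C; filtration of the ammonium salt; then MgBr2·OEt2 (3 equiv), Et2O/CH2Cl2, 35 °C
Reagents that add atoms: magnesium bromide (as diethyl etherate), [Mg+2].[Br-].[Br-]
Why: Sulfonylation of the tertiary cyclopropanol, then magnesium bromide-assisted ionisation in which loss of mesylate is concerted with disrotatory opening of the C4–C20 bond (cyclopropyl-to-allyl cation rearrangement, driven by release of ring strain); bromide collapses on the primary terminus C20. The chain is trans to the leaving group and rotates outward, the favoured sense by the Woodward–Hoffmann rules; the alkene geometry and any secondary bromide at C4 do not matter, because all isomers enter the same π-allyl complex in step 7, and C2 is not part of the allyl system.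

Step 7
Reactants: 13 (4R)-4-{(2E,6S)-1-bromo-6-methyl-9-[(2S)-2,6,6-trimethyloxan-2-yl]non-2-en-2-yl}-2,2-dimethyl-1,3-dioxolane
Product: 14 (4R)-2,2-dimethyl-4-{(6R)-6-methyl-9-[(2S)-2,6,6-trimethyloxan-2-yl]non-1-en-2-yl}-1,3-dioxolane
Conditions: Pd(OAc)2 (5 mol%), PBu3 (20 mol%), HCO2NH4 (3 equiv), dioxane, 80 °C
Reagents that add atoms: none
Why: Palladium-catalysed formate hydrogenolysis of an allylic halide (Tsuji–Trost ionisation, then decarboxylation of the palladium formate): from the σ-allyl complex bound at the less hindered C20, hydride is delivered through a cyclic transition state to the more substituted terminus C4, which makes C4 a methylene and leaves the 1,1-disubstituted alkene C3=C20. PBu3 is the ligand associated with this terminal-alkene outcome, and zerovalent palladium does not ionise the allylic C2–O acetal bond under these neutral conditions.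

Step 8
Reactants: 14 (4R)-2,2-dimethyl-4-{(6R)-6-methyl-9-[(2S)-2,6,6-trimethyloxan-2-yl]non-1-en-2-yl}-1,3-dioxolane
Product: 15 (2R,7R)-7-methyl-3-methylidene-10-[(2S)-2,6,6-trimethyloxan-2-yl]decane-1,2-diol
Conditions: AcOH/H2O/THF (3:1:1), 45 °C
Reagents that add atoms: none
Why: Mild acid hydrolysis of the isopropylidene acetal; aqueous acetic acid is too weak to ionise the secondary allylic C2–O bond or the di-tertiary oxane ether.

Step 9
Reactants: 15 (2R,7R)-7-methyl-3-methylidene-10-[(2S)-2,6,6-trimethyloxan-2-yl]decane-1,2-diol
Product: 16 (2R,7R)-7-methyl-3-methylidene-10-[(2S)-2,6,6-trimethyloxan-2-yl]decane-1,2-diyl diacetate (target)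
Conditions: Ac2O, pyridine, DMAP (cat.), CH2Cl2, 0 °C to rt
Reagents that add atoms: acetic anhydride, CC(=O)OC(C)=O
Why: Acylation of both hydroxyls under nucleophilic catalysis; no strong base or acid is present, so the allylic system and C2 are unaffected and the product is the target.

## Compound list

1 | (R)-linalool, (3R)-3,7-dimethylocta-1,6-dien-3-ol | C=C[C@](C)(O)CCC=C(C)C | starting material
2 | acetoxy[(6R)-6-ethenyl-2,2,6-trimethyloxan-3-yl]mercury (both epimers at the mercury-bearing carbon) | C=C[C@@]1(C)CCC([Hg]OC(C)=O)C(C)(C)O1 | intermediate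
3 | (2R)-2-ethenyl-2,6,6-trimethyloxane | C=C[C@@]1(C)CCCC(C)(C)O1 | intermediate
4 | (2R)-3-bromo-2-methylpropan-1-ol | OC[C@@H](C)CBr | starting material
5 | 9-{2-[(2S)-2,6,6-trimethyloxan-2-yl]ethyl}-9-borabicyclo[3.3.1]nonane | C1CC2CCCC(C1)B2CC[C@@]1(C)CCCC(C)(C)O1 | intermediate
6 | (2S)-2-methyl-5-[(2S)-2,6,6-trimethyloxan-2-yl]pentan-1-ol | OC[C@@H](C)CCC[C@@]1(C)CCCC(C)(C)O1 | intermediate
7 | (2S)-2-methyl-5-[(2S)-2,6,6-trimethyloxan-2-yl]pentyl 4-methylbenzenesulfonate | Cc1ccc(cc1)S(=O)(=O)OC[C@@H](C)CCC[C@@]1(C)CCCC(C)(C)O1 | intermediate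
8 | (2S)-2,6,6-trimethyl-2-[(4S)-4-methyloct-7-en-1-yl]oxane | C=CCC[C@@H](C)CCC[C@@]1(C)CCCC(C)(C)O1 | intermediate
9 | methyl (4S)-2,2-dimethyl-1,3-dioxolane-4-carboxylate | COC(=O)[C@@H]1COC(C)(C)O1 | starting material
10 | 1,1-di(propan-2-yloxy)-2-{(3S)-3-methyl-6-[(2S)-2,6,6-trimethyloxan-2-yl]hexyl}titanacyclopropane | CC(C)O[Ti]1(OC(C)C)CC1CC[C@@H](C)CCC[C@@]2(C)CCCC(C)(C)O2 | intermediate
11 | 1-[(4S)-2,2-dimethyl-1,3-dioxolan-4-yl]-2-{(3S)-3-methyl-6-[(2S)-2,6,6-trimethyloxan-2-yl]hexyl}cyclopropan-1-ol (hydroxyl trans to the hexyl chain; ring centres not fixed in absolute sense and left open in the SMILES) | OC1(CC1CC[C@@H](C)CCC[C@@]2(C)CCCC(C)(C)O2)[C@@H]3COC(C)(C)O3 | intermediate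
12 | 1-[(4S)-2,2-dimethyl-1,3-dioxolan-4-yl]-2-{(3S)-3-methyl-6-[(2S)-2,6,6-trimethyloxan-2-yl]hexyl}cyclopropyl methanesulfonate (ring centres as in 11) | CS(=O)(=O)OC1(CC1CC[C@@H](C)CCC[C@@]2(C)CCCC(C)(C)O2)[C@@H]3COC(C)(C)O3 | intermediate
13 | (4R)-4-{(2E,6S)-1-bromo-6-methyl-9-[(2S)-2,6,6-trimethyloxan-2-yl]non-2-en-2-yl}-2,2-dimethyl-1,3-dioxolane (expected main isomer) | BrC/C(=C/CC[C@@H](C)CCC[C@@]1(C)CCCC(C)(C)O1)[C@@H]2COC(C)(C)O2 | intermediate
14 | (4R)-2,2-dimethyl-4-{(6R)-6-methyl-9-[(2S)-2,6,6-trimethyloxan-2-yl]non-1-en-2-yl}-1,3-dioxolane | C=C(CCC[C@@H](C)CCC[C@@]1(C)CCCC(C)(C)O1)[C@@H]2COC(C)(C)O2 | intermediate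
15 | (2R,7R)-7-methyl-3-methylidene-10-[(2S)-2,6,6-trimethyloxan-2-yl]decane-1,2-diol | C=C(CCC[C@@H](C)CCC[C@@]1(C)CCCC(C)(C)O1)[C@H](CO)O | intermediate
16 | (2R,7R)-7-methyl-3-methylidene-10-[(2S)-2,6,6-trimethyloxan-2-yl]decane-1,2-diyl diacetate | C=C(CCC[C@@H](C)CCC[C@@]1(C)CCCC(C)(C)O1)[C@H](COC(C)=O)OC(C)=O | target

## Step count and least certain steps

Total step count: 9. Longest linear sequence: 9 steps (1 to 16); compounds 4 and 9 enter as purchased materials.

**Step 5 (key step).**
- Most likely failure: incomplete alkene exchange on titanium. The cyclopentene titanacyclopropane is then consumed by ester 9, or the Grignard reagent adds directly to 9, and alkene 8 is returned unchanged. Partial enolisation at C2 under a local excess of Grignard reagent is the second concern.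
- Fallback (C3 delivered as a preformed alkenyl electrophile, C3–C4 made by B-alkyl Suzuki–Miyaura coupling). It sets out from tosylate 7 and returns at acetonide 14.
  - Copper-catalysed coupling of 7 with CH2=CHMgBr (CuI cat., THF) gives (2S)-2,6,6-trimethyl-2-[(4S)-4-methylhept-6-en-1-yl]oxane F1.
  - Hydroboration of F1 with 9-BBN gives 9-{(4R)-4-methyl-7-[(2S)-2,6,6-trimethyloxan-2-yl]heptyl}-9-borabicyclo[3.3.1]nonane F2.
  - In parallel, ester 9 is converted with N,O-dimethylhydroxylamine hydrochloride and i-PrMgCl into (4S)-N-methoxy-N,2,2-trimethyl-1,3-dioxolane-4-carboxamide F3.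
  - F3 with MeMgBr gives 1-[(4S)-2,2-dimethyl-1,3-dioxolan-4-yl]ethan-1-one F4.
  - Kinetic deprotonation of F4 at the methyl group (KN(SiMe3)2, −78 °C) and trapping with PhNTf2 gives 1-[(4S)-2,2-dimethyl-1,3-dioxolan-4-yl]ethenyl trifluoromethanesulfonate F5.
  - Coupling of F2 with F5 (Pd(dppf)Cl2, K3PO4, THF/DMF/H2O) gives 14, and the route continues with step 8.

**Step 2.**
- Most likely failure: the free hydroxyl of 4. Under KOt-Bu its alkoxide may close onto the bromide to form an oxetane, or tie up the borane, before the nickel catalyst engages the β-branched bromide.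
- Fallback (roles and metal inverted: Grignard reagent at C9, sulfonate at C8, copper catalysis). It sets out from 3 and returns at alkene 8, replacing steps 2–4.
  - Hydroboration of 3 to 5, then bromination (Br2, NaOMe), gives (2R)-2-(2-bromoethyl)-2,6,6-trimethyloxane F6.
  - Magnesium insertion into F6 gives bromo{2-[(2R)-2,6,6-trimethyloxan-2-yl]ethyl}magnesium F7.
  - Separately, purchased (2S)-3-bromo-2-methylpropan-1-ol is coupled with excess CH2=CHCH2MgCl (Li2CuCl4 cat.) to (2R)-2-methylhex-5-en-1-ol F8.
  - Tosylation of F8 gives (2R)-2-methylhex-5-en-1-yl 4-methylbenzenesulfonate F9.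
  - Li2CuCl4-catalysed coupling of F7 with F9 gives 8.

**Step 6.**
- Most likely failure: the Lewis acid MgBr2 attacks the acetonide, or the allyl cation loses a proton to a diene (or is intercepted by the C1 oxygen) before bromide collapses.
- Fallback (buffered solvolysis, then a neutral bromination). It sets out from cyclopropanol 11 and returns at bromide 13.
  - Mesylate 12 is formed as before and solvolysed without Lewis acid (aqueous acetone, CaCO3, 50 °C).
  - This gives (2Z,6S)-2-[(4R)-2,2-dimethyl-1,3-dioxolan-4-yl]-6-methyl-9-[(2S)-2,6,6-trimethyloxan-2-yl]non-2-en-1-ol F10.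
  - An Appel reaction (CBr4, PPh3, CH2Cl2, 0 °C) converts F10 into 13.

**Step 7.**
- Most likely failure: poor regioselectivity of hydride delivery (hydride to C20 gives the trisubstituted C3=C4 isomer with a C20 methyl), or β-hydride elimination of the π-allyl complex to a diene.
- Fallback (a pericyclic reductive transposition in which the hydrogen can only arrive at C4). It sets out from 13 and returns at 14.
  - N-Alkylation of N′-(propan-2-ylidene)-2-nitrobenzenesulfonohydrazide with 13 (K2CO3, DMF) gives N-{(2Z,6S)-2-[(4R)-2,2-dimethyl-1,3-dioxolan-4-yl]-6-methyl-9-[(2S)-2,6,6-trimethyloxan-2-yl]non-2-en-1-yl}-2-nitro-N′-(propan-2-ylidene)benzenesulfonohydrazide F11.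
  - Mild hydrolysis (trifluoroethanol/water) removes the hydrazone and the sulfinate and releases {(2Z,6S)-2-[(4R)-2,2-dimethyl-1,3-dioxolan-4-yl]-6-methyl-9-[(2S)-2,6,6-trimethyloxan-2-yl]non-2-en-1-yl}diazene F12.
  - F12 loses dinitrogen in a retro-ene process with transfer of hydrogen to C4 and gives 14.

## Further compounds

F1 | step 5 | (2S)-2,6,6-trimethyl-2-[(4S)-4-methylhept-6-en-1-yl]oxane | C=CC[C@@H](C)CCC[C@@]1(C)CCCC(C)(C)O1
F2 | step 5 | 9-{(4R)-4-methyl-7-[(2S)-2,6,6-trimethyloxan-2-yl]heptyl}-9-borabicyclo[3.3.1]nonane | C1CC2CCCC(C1)B2CCC[C@@H](C)CCC[C@@]1(C)CCCC(C)(C)O1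
F3 | step 5 | (4S)-N-methoxy-N,2,2-trimethyl-1,3-dioxolane-4-carboxamide | CON(C)C(=O)[C@@H]1COC(C)(C)O1
F4 | step 5 | 1-[(4S)-2,2-dimethyl-1,3-dioxolan-4-yl]ethan-1-one | CC(=O)[C@@H]1COC(C)(C)O1
F5 | step 5 | 1-[(4S)-2,2-dimethyl-1,3-dioxolan-4-yl]ethenyl trifluoromethanesulfonate | C=C(OS(=O)(=O)C(F)(F)F)[C@@H]1COC(C)(C)O1
F6 | step 2 | (2R)-2-(2-bromoethyl)-2,6,6-trimethyloxane | BrCC[C@@]1(C)CCCC(C)(C)O1
F7 | step 2 | bromo{2-[(2R)-2,6,6-trimethyloxan-2-yl]ethyl}magnesium | Br[Mg]CC[C@@]1(C)CCCC(C)(C)O1
F8 | step 2 | (2R)-2-methylhex-5-en-1-ol | C=CCC[C@@H](C)CO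
F9 | step 2 | (2R)-2-methylhex-5-en-1-yl 4-methylbenzenesulfonate | C=CCC[C@@H](C)COS(=O)(=O)c1ccc(C)cc1
F10 | step 6 | (2Z,6S)-2-[(4R)-2,2-dimethyl-1,3-dioxolan-4-yl]-6-methyl-9-[(2S)-2,6,6-trimethyloxan-2-yl]non-2-en-1-ol | OC/C(=C/CC[C@@H](C)CCC[C@@]1(C)CCCC(C)(C)O1)[C@@H]2COC(C)(C)O2
F11 | step 7 | N-{(2Z,6S)-2-[(4R)-2,2-dimethyl-1,3-dioxolan-4-yl]-6-methyl-9-[(2S)-2,6,6-trimethyloxan-2-yl]non-2-en-1-yl}-2-nitro-N′-(propan-2-ylidene)benzenesulfonohydrazide | CC(C)=NN(C/C(=C/CC[C@@H](C)CCC[C@@]1(C)CCCC(C)(C)O1)[C@@H]2COC(C)(C)O2)S(=O)(=O)c3ccccc3[N+](=O)[O-]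
F12 | step 7 | {(2Z,6S)-2-[(4R)-2,2-dimethyl-1,3-dioxolan-4-yl]-6-methyl-9-[(2S)-2,6,6-trimethyloxan-2-yl]non-2-en-1-yl}diazene | N=NC/C(=C/CC[C@@H](C)CCC[C@@]1(C)CCCC(C)(C)O1)[C@@H]2COC(C)(C)O2
A1 | alternative 1 | (5S)-1-[(4S)-2,2-dimethyl-1,3-dioxolan-4-yl]-5-methyl-8-[(2S)-2,6,6-trimethyloxan-2-yl]octan-1-one | O=C(CCC[C@@H](C)CCC[C@@]1(C)CCCC(C)(C)O1)[C@@H]2COC(C)(C)O2
A2 | alternative 1 | bromo{(4S)-4-methyl-7-[(2S)-2,6,6-trimethyloxan-2-yl]heptyl}magnesium | Br[Mg]CCC[C@@H](C)CCC[C@@]1(C)CCCC(C)(C)O1
A3 | alternative 2 | (2R)-2,6,6-trimethyloxane-2-carbaldehyde | O=C[C@@]1(C)CCCC(C)(C)O1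
A4 | alternative 2 | [(3R)-3,7-dimethyloct-6-en-1-yl]triphenylphosphonium bromide | CC(C)=CCC[C@@H](C)CC[P+](c1ccccc1)(c1ccccc1)c1ccccc1.[Br-]
A5 | alternative 2 | (2R)-2-[(1Z,4R)-4,8-dimethylnona-1,7-dien-1-yl]-2,6,6-trimethyloxane | CC(C)=CCC[C@@H](C)C/C=C\[C@@]1(C)CCCC(C)(C)O1
A6 | alternative 3 | (2E,7R)-3,7-dimethyl-10-[(2S)-2,6,6-trimethyloxan-2-yl]dec-2-en-1-ol | OC/C=C(\C)CCC[C@@H](C)CCC[C@@]1(C)CCCC(C)(C)O1
A7 | alternative 3 | {(2S,3S)-3-methyl-3-[(4S)-4-methyl-7-((2S)-2,6,6-trimethyloxan-2-yl)heptyl]oxiran-2-yl}methanol | OC[C@@H]1O[C@@]1(C)CCC[C@@H](C)CCC[C@@]2(C)CCCC(C)(C)O2
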